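**Plan**

- Numbering (labdane): ring A = C1–C5 and C10; ring B = C5–C10; C17 = the CH2OH carbon on C8; C11–C12 = the chain from C9 to the butenolide (C13–C16); C19 = the carboxyl carbon on C4; C20 = the methyl on C10.
- Retrosynthesis: cut C12–C13 (sp3–sp2 Suzuki–Miyaura coupling), then C11=C12 (Wittig methylenation of the lactol of a C17–O–C11 lactone), then C7–C8 and C9–C10 together (ring B), then C5–C6 (Stille coupling) and C4–CH3. This leaves tert-butyl 2-oxocyclohexanecarboxylate and ethyl (E)-4-hydroxybut-2-enoate.
- Enabling feature: in ring B the C8–C9 unit carries trans CH2OH (C17) and C11, and O17 lies 1,3 across ring B from C6. A temporary oxygen on C6 (silyl dienol ether; diene C10=C5–C6=C7 on ring A) can therefore be tied to O17 through Si(iPr)2, while C11 as an ester activates the (E)-C8=C9 dienophile. Ring B then closes by a silicon-tethered type 2 intramolecular Diels–Alder reaction.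
- Forward order: ring A with quaternary C4, then enol triflate, then C6/C7 acetyl, then silaketal, then ring B (with a temporary seven-membered O–Si–O ring), then removal of silicon and the C6 oxygen, then lactone, lactol, vinyl, butenolide, and free acid.
- Stereochemistry: C4 from a valine-derived chiral enamine methylation; C10, C8 and C9 from the cycloaddition (C4 face control, tether-enforced endo C17, retained E geometry); C5 from α-face protonation of the C5=C6 enol (trans-decalin).

Key step: step 8

Assumption: tert-butyl 2-oxocyclohexane-1-carboxylate (1) is taken as a catalogue compound.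
Assumption: in step 2 the weakly solvated lithio-enamine of the (S)-valine ester is methylated anti to the isopropyl group, which corresponds to (S) at C4; if the sense were the opposite, the (R)-valine ester would be used.

**Step 1**
Reactants: 1 tert-butyl 2-oxocyclohexane-1-carboxylate; 2 tert-butyl L-valinate
Product: 3 tert-butyl 2-{[(2S)-1-tert-butoxy-3-methyl-1-oxobutan-2-yl]amino}cyclohex-1-ene-1-carboxylate
Conditions: AcOH (cat.), 4 Å MS, PhMe, 60 °C
Reagents that add atoms: none
Why: Condensation of a β-keto ester with a primary amine should give the hydrogen-bonded β-enamino ester (enamine formation); no new stereocentre arises.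

**Step 2**
Reactants: 3 enamino ester
Product: 6 tert-butyl (1S)-1-methyl-2-oxocyclohexane-1-carboxylate, via lithio-enamine 4 (not isolated), via methylated imine 5 (not isolated)
Conditions: LDA, PhMe, −78 °C; THF (2 equiv); MeI, −78 → −40 °C; then 10% aq. citric acid, rt
Reagents that add atoms: iodomethane, CI; water, O
Why: Asymmetric alkylation of a chelated chiral lithio-enamine (lithium held by N and the valine ester carbonyl) should place the methyl on C4 anti to the isopropyl group to set the (S) quaternary centre, and the non-conjugated imine hydrolyses under mild acid with return of the auxiliary.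

**Step 3**
Reactants: 6 (S)-keto ester
Product: 8 tert-butyl (1S)-1,3-dimethyl-2-oxocyclohexane-1-carboxylate (both C3 epimers), via lithium enolate 7 (not isolated)
Conditions: LDA, THF, −78 °C; MeI, DMPU, −78 → −20 °C
Reagents that add atoms: iodomethane, CI
Why: Only the CH2 next to the ketone (the future C10) is enolisable, so enolate alkylation should methylate there; the new centre is formed as a mixture, which does not matter because it becomes sp2 in step 4.

**Step 4**
Reactants: 8 dimethyl keto ester
Product: 10 tert-butyl (1S)-1,3-dimethyl-2-(trifluoromethanesulfonyloxy)cyclohex-2-ene-1-carboxylate, via potassium enolate 9 (not isolated)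
Conditions: KHMDS, THF, −78 → 0 °C; PhNTf2, −78 °C → rt
Reagents that add atoms: N-phenylbis(trifluoromethanesulfonimide), O=S(=O)(N(c1ccccc1)S(=O)(=O)C(F)(F)F)C(F)(F)F
Why: The single remaining α-hydrogen leads to one tetrasubstituted enolate, which should be O-sulfonylated (enol triflate formation) to fix the C5=C10 double bond.

**Step 5**
Reactants: 10 enol triflate
Product: 12 tert-butyl (1S)-2-acetyl-1,3-dimethylcyclohex-2-ene-1-carboxylate, via ethoxydiene 11 (not isolated)
Conditions: tributyl(1-ethoxyvinyl)stannane, Pd(PPh3)4 (10 mol %), CuCl, LiCl, DMSO, 60 °C; then 1 M HCl, THF, 0 °C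
Reagents that add atoms: tributyl(1-ethoxyvinyl)stannane, CCCC[Sn](CCCC)(CCCC)C(=C)OCC; water, O
Why: Stille coupling of a hindered alkenyl triflate is helped by tin-to-copper transmetalation (CuCl/LiCl), and hydrolysis of the enol ether should unveil the methyl ketone that supplies C6 and C7.

**Step 6**
Reactants: 13 monoethyl fumarate
Product: 14 ethyl (2E)-4-hydroxybut-2-enoate
Conditions: BH3·THF, THF, −10 °C → rt
Reagents that add atoms: none
Why: Borane reduces a carboxylic acid much faster than an ester or a conjugated alkene (chemoselective borane reduction), so the E-alkene and the ester should survive.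

**Step 7**
Reactants: 12 ring A enone; 14 ethyl (2E)-4-hydroxybut-2-enoate
Product: 17 ethyl (2E)-4-{[({1-[(6S)-6-(tert-butoxycarbonyl)-2,6-dimethylcyclohex-1-en-1-yl]ethenyl}oxy)di(propan-2-yl)silyl]oxy}but-2-enoate, via lithium dienolate 15 (not isolated), via chlorosilyl dienol ether 16 (not isolated)
Conditions: LDA, THF, −78 °C; iPr2SiCl2 (3 equiv), −78 → 0 °C; volatiles removed in vacuo; then 14, imidazole, CH2Cl2, 0 °C → rt
Reagents that add atoms: dichlorodi(propan-2-yl)silane, CC(C)[Si](Cl)(Cl)C(C)C
Why: Kinetic deprotonation of the twisted enone at the acetyl methyl gives the cross-conjugated dienolate, and stepwise substitution at silicon (enolate first, then the alcohol; the second Si–Cl is slower than the first) should give the unsymmetrical silyl acetal (silyl enol ether/silyl ether formation).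

**Step 8**
Reactants: 17 silaketal triene
Product: 18 bridged cycloadduct (Δ5-octalin; C6–O and C17–O joined by Si(iPr)2; 4β-CO2tBu, 10β-CH3, 9β-CO2Et, 8α-CH2O)
Conditions: PhMe (0.01 M), BHT, 2,6-di-tert-butyl-4-methylpyridine (cat.), 150 °C, sealed tube
Reagents that add atoms: none
Why: This is a thermal, concerted but asynchronous [4+2] cycloaddition of the 2-siloxy diene C10=C5–C6=C7 with the tethered (E)-enoate C8=C9, that is, a type 2 intramolecular Diels–Alder reaction (tether on the inner diene carbon C6), whose closest known relatives are type 2 cycloadditions of dienes joined to the dienophile through a cleavable silyl acetal. Ring B closes in the ordinary six-membered suprafacial mode, the C7–C8 bond (enol-ether carbon onto the enoate β-carbon) running ahead of the C9–C10 bond that creates the quaternary centre, while the temporary seven-membered 1,3-dioxa-2-silacycloheptane (C6–O–Si–O–C17–C8–C7) closes in the bridged 1,3-mode to give a bicyclo[4.3.1]decene with a bridgehead enol ether C5=C6. C8 is set by the tether, which can span C6 and C8 only when C17 lies endo under the diene, so C17 ends anti to C20; C9 follows from the retained E geometry, which puts the ester exo, trans to C17 and syn to C20; C10 is set by C4, whose tert-butoxycarbonyl group stands pseudoaxial on ring A so that the tethered dienophile adds to the opposite (methyl) face and C20 ends cis to C19. The step needs regio-, endo/exo- and π-facial selectivity: the first is secured twice (tether length and matched polarisation), the second by the tether alone, and the third by C4, which is the least certain.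

**Step 9**
Reactants: 18 bridged cycloadduct
Product: 20 keto lactone (6-oxo trans-decalin with a trans-fused C17–O–C11(=O) γ-lactone on C8/C9), via hydroxy keto ester 19 (not isolated)
Conditions: HF·pyridine, THF, 0 °C → rt; then PPTS (cat.), PhMe, 70 °C
Reagents that add atoms: none
Why: Fluoride-assisted cleavage of both Si–O bonds frees the C6 enol, which should be protonated at C5 from the α-face (the β-face is covered by C20 and the axial ester) to give the trans-decalin, also the thermodynamic isomer, and mild acid closes the lactone between the trans-diequatorial CH2OH and ester (lactonisation).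

**Step 10**
Reactants: 20 keto lactone
Product: 21 C6 tosylhydrazone of 20
Conditions: TsNHNH2, PPTS (cat.), 4 Å MS, THF, 60 °C
Reagents that add atoms: 4-methylbenzenesulfonohydrazide, Cc1ccc(cc1)S(=O)(=O)NN
Why: Hydrazone condensation at the only ketone should proceed under mild acid that the tert-butyl ester and the lactone tolerate.

**Step 11**
Reactants: 21 tosylhydrazone
Product: 23 lactone with C6 as CH2, via N-boryl tosylhydrazine 22 (not isolated)
Conditions: catecholborane, CHCl3, 0 °C → rt; then NaOAc·3H2O, reflux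
Reagents that add atoms: none
Why: Hydride delivery to C=N followed by acetate-induced loss of sulfinate and then N2 from the diazene should leave a CH2 group (tosylhydrazone reduction), without base strong enough to touch C5 or C9.

**Step 12**
Reactants: 23 lactone
Product: 24 lactol (C11 hemiacetal, both anomers)
Conditions: DIBAL-H (1.2 equiv), CH2Cl2, −78 °C; aq. Rochelle salt
Reagents that add atoms: none
Why: Partial reduction of a γ-lactone to the lactol at low temperature is standard (DIBAL-H reduction), and the axial tert-butyl ester on quaternary C4 is too hindered to compete.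

**Step 13**
Reactants: 24 lactol
Product: 25 tert-butyl (1S,4aR,5S,6R,8aR)-5-ethenyl-6-(hydroxymethyl)-1,4a-dimethyldecahydronaphthalene-1-carboxylate
Conditions: Ph3PCH3Br, KOtBu, THF, 0 → 50 °C
Reagents that add atoms: methyltriphenylphosphonium bromide, C[P+](c1ccccc1)(c1ccccc1)c1ccccc1.[Br-]
Why: Wittig methylenation of the open hydroxy aldehyde form should install C12 and free the C17 hydroxyl in one step; the C9 formyl group is already in the stable equatorial position, so base does not change C9.

**Step 14**
Reactants: 26 furan-2(5H)-one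
Product: 28 3-bromofuran-2(5H)-one, via dibromolactone 27 (not isolated)
Conditions: Br2, CH2Cl2, 0 °C → rt; then Et3N, 0 °C
Reagents that add atoms: bromine, BrBr
Why: Bromine addition to the alkene and loss of HBr through the acidic α-hydrogen (addition–elimination) should give the α-bromo butenolide.

**Step 15**
Reactants: 25 vinyl alcohol; 28 3-bromofuran-2(5H)-one
Product: 30 tert-butyl (1S,4aR,5S,6R,8aR)-6-(hydroxymethyl)-1,4a-dimethyl-5-[2-(2-oxo-2,5-dihydrofuran-3-yl)ethyl]decahydronaphthalene-1-carboxylate, via bis-borane 29 (not isolated)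
Conditions: 9-BBN (3 equiv), THF, 0 °C → rt; then 28, PdCl2(dppf) (10 mol %), AsPh3, Cs2CO3, DMF/H2O, rt
Reagents that add atoms: none
Why: Anti-Markovnikov hydroboration of the monosubstituted alkene puts boron on C12, and B-alkyl Suzuki–Miyaura coupling with the α-bromo enoate-type partner should form C12–C13 with the butenolide intact.

**Step 16**
Reactants: 30 tert-butyl ester
Product: 31 (1S,4aR,5S,6R,8aR)-6-(hydroxymethyl)-1,4a-dimethyl-5-[2-(2-oxo-2,5-dihydrofuran-3-yl)ethyl]decahydronaphthalene-1-carboxylic acid (target)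
Conditions: TFA, CH2Cl2, 0 °C → rt; then aq. NaHCO3/MeOH, acidify to pH 3
Reagents that add atoms: none
Why: Acid cleavage of a tert-butyl ester goes through the tert-butyl cation and is not slowed by the hindrance at C19; a trifluoroacetate that may form at the primary alcohol should be solvolysed in the methanolic bicarbonate work-up.

**Compound list**

1 | tert-butyl 2-oxocyclohexane-1-carboxylate | O=C1CCCCC1C(=O)OC(C)(C)C | starting material
2 | tert-butyl L-valinate | CC(C)[C@H](N)C(=O)OC(C)(C)C | starting material
3 | tert-butyl 2-{[(2S)-1-tert-butoxy-3-methyl-1-oxobutan-2-yl]amino}cyclohex-1-ene-1-carboxylate | CC(C)[C@H](NC1=C(C(=O)OC(C)(C)C)CCCC1)C(=O)OC(C)(C)C | intermediate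
4 | lithio-enamine (N-lithium salt of 3, formed in the flask) | CC(C)[C@H]([N-]C1=C(C(=O)OC(C)(C)C)CCCC1)C(=O)OC(C)(C)C.[Li+] | intermediate
5 | tert-butyl (1S)-2-{[(2S)-1-tert-butoxy-3-methyl-1-oxobutan-2-yl]imino}-1-methylcyclohexane-1-carboxylate (formed in the flask) | CC(C)[C@H](N=C1CCCC[C@]1(C)C(=O)OC(C)(C)C)C(=O)OC(C)(C)C | intermediate
6 | tert-butyl (1S)-1-methyl-2-oxocyclohexane-1-carboxylate | O=C1CCCC[C@]1(C)C(=O)OC(C)(C)C | intermediate
7 | lithium enolate of 6 (formed in the flask) | [Li+].[O-]C1=CCCC[C@]1(C)C(=O)OC(C)(C)C | intermediate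
8 | tert-butyl (1S)-1,3-dimethyl-2-oxocyclohexane-1-carboxylate (both C3 epimers) | CC1CCC[C@](C)(C(=O)OC(C)(C)C)C1=O | intermediate
9 | potassium enolate of 8 (formed in the flask) | [K+].[O-]C1=C(C)CCC[C@]1(C)C(=O)OC(C)(C)C | intermediate
10 | tert-butyl (1S)-1,3-dimethyl-2-(trifluoromethanesulfonyloxy)cyclohex-2-ene-1-carboxylate | C1CC[C@](C)(C(=O)OC(C)(C)C)C(OS(=O)(=O)C(F)(F)F)=C1C | intermediate
11 | tert-butyl (1S)-2-(1-ethoxyethenyl)-1,3-dimethylcyclohex-2-ene-1-carboxylate (formed in the flask) | C1CC[C@](C)(C(=O)OC(C)(C)C)C(C(=C)OCC)=C1C | intermediate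
12 | tert-butyl (1S)-2-acetyl-1,3-dimethylcyclohex-2-ene-1-carboxylate | C1CC[C@](C)(C(=O)OC(C)(C)C)C(C(C)=O)=C1C | intermediate
13 | monoethyl fumarate, (2E)-4-ethoxy-4-oxobut-2-enoic acid | CCOC(=O)/C=C/C(=O)O | starting material
14 | ethyl (2E)-4-hydroxybut-2-enoate | CCOC(=O)/C=C/CO | intermediate
15 | lithium dienolate of 12 (O-lithium, C6=C7; formed in the flask) | C1CC[C@](C)(C(=O)OC(C)(C)C)C(C(=C)[O-])=C1C.[Li+] | intermediate
16 | tert-butyl (1S)-2-(1-{[chlorodi(propan-2-yl)silyl]oxy}ethenyl)-1,3-dimethylcyclohex-2-ene-1-carboxylate (formed in the flask) | C1CC[C@](C)(C(=O)OC(C)(C)C)C(C(=C)O[Si](Cl)(C(C)C)C(C)C)=C1C | intermediate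
17 | ethyl (2E)-4-{[({1-[(6S)-6-(tert-butoxycarbonyl)-2,6-dimethylcyclohex-1-en-1-yl]ethenyl}oxy)di(propan-2-yl)silyl]oxy}but-2-enoate | C1CC[C@](C)(C(=O)OC(C)(C)C)C(C(=C)O[Si](C(C)C)(C(C)C)OC/C=C/C(=O)OCC)=C1C | intermediate
18 | bridged cycloadduct: Δ5-octalin, 4α-CH3, 4β-CO2tBu, 10β-CH3, 9β-CO2Et (9α-H), 8α-CH2O (8β-H), O6 and O17 joined by Si(iPr)2 | C[C@]12CCC[C@](C)(C(=O)OC(C)(C)C)C1=C3C[C@@H](CO[Si](C(C)C)(C(C)C)O3)[C@@H]2C(=O)OCC | intermediate
19 | hydroxy keto ester: trans-decalin (5α-H), 6-oxo, 8α-CH2OH, 9β-CO2Et, 4α-CH3, 4β-CO2tBu, 10β-CH3 (formed in the flask) | C[C@]12CCC[C@](C)(C(=O)OC(C)(C)C)[C@@H]1C(=O)C[C@@H](CO)[C@@H]2C(=O)OCC | intermediate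
20 | keto lactone: as 19 with O17 acylated by C11 (trans-fused γ-lactone on C8/C9) | C[C@]12CCC[C@](C)(C(=O)OC(C)(C)C)[C@@H]1C(=O)C[C@@H](CO3)[C@@H]2C3=O | intermediate
21 | C6 tosylhydrazone of 20 | C[C@]12CCC[C@](C)(C(=O)OC(C)(C)C)[C@@H]1C(=NNS(=O)(=O)c1ccc(C)cc1)C[C@@H](CO3)[C@@H]2C3=O | intermediate
22 | N-(1,3,2-benzodioxaborol-2-yl) tosylhydrazine at C6 (formed in the flask) | C[C@]12CCC[C@](C)(C(=O)OC(C)(C)C)[C@@H]1C(N(B3Oc4ccccc4O3)NS(=O)(=O)c3ccc(C)cc3)C[C@@H](CO5)[C@@H]2C5=O | intermediate
23 | lactone: 6-deoxo analogue of 20 | C[C@]12CCC[C@](C)(C(=O)OC(C)(C)C)[C@@H]1CC[C@@H](CO3)[C@@H]2C3=O | intermediate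
24 | lactol: C11 hemiacetal of 23 (both anomers) | C[C@]12CCC[C@](C)(C(=O)OC(C)(C)C)[C@@H]1CC[C@@H](CO3)[C@@H]2C3O | intermediate
25 | tert-butyl (1S,4aR,5S,6R,8aR)-5-ethenyl-6-(hydroxymethyl)-1,4a-dimethyldecahydronaphthalene-1-carboxylate | C[C@]12CCC[C@](C)(C(=O)OC(C)(C)C)[C@@H]1CC[C@@H](CO)[C@@H]2C=C | intermediate
26 | furan-2(5H)-one | O=C1OCC=C1 | starting material
27 | trans-3,4-dibromooxolan-2-one (racemic, formed in the flask) | O=C1OCC(Br)C1Br | intermediate
28 | 3-bromofuran-2(5H)-one | O=C1OCC=C1Br | intermediate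
29 | bis-borane: C12–B and O17–B 9-borabicyclo[3.3.1]nonan-9-yl derivative of 25 (formed in the flask) | C[C@]12CCC[C@](C)(C(=O)OC(C)(C)C)[C@@H]1CC[C@@H](COB3C4CCCC3CCC4)[C@@H]2CCB1C2CCCC1CCC2 | intermediate
30 | tert-butyl (1S,4aR,5S,6R,8aR)-6-(hydroxymethyl)-1,4a-dimethyl-5-[2-(2-oxo-2,5-dihydrofuran-3-yl)ethyl]decahydronaphthalene-1-carboxylate | C[C@]12CCC[C@](C)(C(=O)OC(C)(C)C)[C@@H]1CC[C@@H](CO)[C@@H]2CCC1=CCOC1=O | intermediate
31 | (1S,4aR,5S,6R,8aR)-6-(hydroxymethyl)-1,4a-dimethyl-5-[2-(2-oxo-2,5-dihydrofuran-3-yl)ethyl]decahydronaphthalene-1-carboxylic acid | C[C@]12CCC[C@](C)(C(=O)O)[C@@H]1CC[C@@H](CO)[C@@H]2CCC1=CCOC1=O | target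

**Step count and risks**

Total step count: 16. Longest linear sequence: 14 (steps 1–5, 7–13, 15, 16).

Steps most likely to fail:

1. Step 8. The bridged closure may be too slow at a temperature the substrate tolerates: the quaternary C9–C10 bond forms late, so a [1,5]-hydrogen shift from the cis methyl group (C20) to C7, or loss of the silyl enol ether, may overtake the cycloaddition; leakage to the other diene face is also possible. Fallback, from 12 back to 20, by an untethered cycloaddition with the C9 centre corrected afterwards: soft enolisation of 12 (TBSOTf, Et3N, CH2Cl2) should give the tert-butyldimethylsilyl dienol ether F1. An intermolecular Diels–Alder reaction of F1 with furan-2(5H)-one 26 under high pressure (CH2Cl2, 1.2 GPa, rt) should give the endo adduct, the cis-fused lactone silyl enol ether F2, with C7 bonded to the butenolide β-carbon by polarisation and C17 on the α-face by the endo rule. HF·pyridine should then give the keto cis-lactone F3 (the C9 epimer of 20). Catalytic NaOEt in EtOH opens the lactone and equilibrates C9 through the open ethyl ester to the equatorial 9β-ester, which is 19, and this is closed to 20 with PPTS as in step 9.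

2. Step 10. Condensation at the C6 carbonyl may stall, because C5 next to it sits between two quaternary carbons, and forcing it with stronger acid would cost the tert-butyl ester. Fallback, from 20 back to 23, by removing the oxygen through an enol triflate: kinetic enolisation of 20 toward C7 (KHMDS, THF, −78 °C) and trapping with PhNTf2 should give the C6=C7 enol triflate F4. Palladium-catalysed formate reduction (Pd(OAc)2, PPh3, Bu3N, HCO2H, DMF, 60 °C) should give the Δ6 alkene lactone F5, and hydrogenation (H2, Pd/C, EtOAc) returns 23.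

3. Step 15. Base-induced decomposition of the bromobutenolide or slow transmetalation of the B-alkyl group next to the crowded decalin may leave only protodeboronation. Fallback, from 25 to 31, building the butenolide by olefination and alkene migration:
   - TBSCl/imidazole should give the silyl ether F6.
   - 9-BBN then NaOH/H2O2 should give the C12 primary alcohol F7.
   - DMP oxidation should give the aldehyde F8.
   - A Wittig reaction with the stabilised ylide α-(triphenylphosphoranylidene)-γ-butyrolactone (PhMe, 80 °C) should give the (E)-alkylidene lactone F9.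
   - RhCl3·3H2O (cat.) in EtOH at 80 °C should move the exocyclic double bond into the ring to give the protected butenolide F10.
   - TFA/CH2Cl2/H2O then removes the silyl ether and the tert-butyl ester to reach 31.

**Further compounds**

F1 | step 8 | tert-butyl (1S)-2-(1-{[tert-butyl(dimethyl)silyl]oxy}ethenyl)-1,3-dimethylcyclohex-2-ene-1-carboxylate | C1CC[C@](C)(C(=O)OC(C)(C)C)C(C(=C)O[Si](C)(C)C(C)(C)C)=C1C
F2 | step 8 | endo adduct: C5=C6 tert-butyldimethylsilyl enol ether with cis-fused C17–O–C11(=O) lactone (C17 α, C11 α) | C[C@]12CCC[C@](C)(C(=O)OC(C)(C)C)C1=C(O[Si](C)(C)C(C)(C)C)C[C@@H](CO3)[C@H]2C3=O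
F3 | step 8 | keto cis-lactone (C9 epimer of 20) | C[C@]12CCC[C@](C)(C(=O)OC(C)(C)C)[C@@H]1C(=O)C[C@@H](CO3)[C@H]2C3=O
F4 | step 10 | C6=C7 enol triflate of 20 | C[C@]12CCC[C@](C)(C(=O)OC(C)(C)C)[C@@H]1C(OS(=O)(=O)C(F)(F)F)=C[C@@H](CO3)[C@@H]2C3=O
F5 | step 10 | Δ6 alkene lactone | C[C@]12CCC[C@](C)(C(=O)OC(C)(C)C)[C@@H]1C=C[C@@H](CO3)[C@@H]2C3=O
F6 | step 15 | tert-butyldimethylsilyl ether of 25 | C[C@]12CCC[C@](C)(C(=O)OC(C)(C)C)[C@@H]1CC[C@@H](CO[Si](C)(C)C(C)(C)C)[C@@H]2C=C
F7 | step 15 | C12 primary alcohol (O17 silyl ether) | C[C@]12CCC[C@](C)(C(=O)OC(C)(C)C)[C@@H]1CC[C@@H](CO[Si](C)(C)C(C)(C)C)[C@@H]2CCO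
F8 | step 15 | C12 aldehyde (O17 silyl ether) | C[C@]12CCC[C@](C)(C(=O)OC(C)(C)C)[C@@H]1CC[C@@H](CO[Si](C)(C)C(C)(C)C)[C@@H]2CC=O
F9 | step 15 | (E)-α-alkylidene-γ-butyrolactone (C12=C13, O17 silyl ether) | C[C@]12CCC[C@](C)(C(=O)OC(C)(C)C)[C@@H]1CC[C@@H](CO[Si](C)(C)C(C)(C)C)[C@@H]2C/C=C1/C(=O)OCC1
F10 | step 15 | O17 tert-butyldimethylsilyl ether of 30 | C[C@]12CCC[C@](C)(C(=O)OC(C)(C)C)[C@@H]1CC[C@@H](CO[Si](C)(C)C(C)(C)C)[C@@H]2CCC1=CCOC1=O
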